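The readings were computed for substances that don't exist, and the scatter is random.

| flask | left-handed substrate | right-handed substrate | coupling partner | free catalyst | remark | time |
|---|---|---|---|---|---|---|
| dawn | 0.070 M | 0.070 M | 1.2 equiv | 0.1 mol% | run made earlier |  |
| midnight | 0.11 M | 0.11 M | 1.2 equiv | 0.1 mol% | run made earlier |  |
| autumn | 0.050 M | 0.050 M | 0.60 equiv | 0.1 mol% | run made earlier |  |
| flask | 0.050 M | 0.050 M | 1.20 equiv | 0.1 mol% |  | 15 d |

| run | time / d | left-handed substrate / % | left-handed product / % | right-handed substrate / % |
|---|---|---|---|---|
| dawn | 1.25 | 26.4 | 23.5 | 48.4 |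
| dawn | 2.50 | 27.1 | 23.2 | 49.3 |
| dawn | 4.00 | 27.5 | 23.0 | 48.8 |
| dawn | 5.00 | 26.1 | 24.7 | 49.3 |
| dawn | 6.00 | 26.8 | 24.5 | 49.0 |
| dawn | 8.00 | 26.1 | 24.4 | 49.0 |
| dawn | 10.0 | 26.8 | 23.4 | 48.9 |
| midnight | 1.25 | 15.1 | 34.5 | 47.6 |
| midnight | 2.50 | 15.5 | 36.1 | 47.9 |
| midnight | 4.00 | 15.1 | 35.8 | 48.0 |
| midnight | 5.00 | 15.1 | 35.4 | 47.3 |
| midnight | 6.00 | 14.9 | 34.9 | 48.0 |
| midnight | 8.00 | 14.9 | 35.3 | 49.0 |
| midnight | 10.0 | 15.4 | 34.7 | 47.9 |
| autumn | 0.625 | 41.8 | 8.9 | 49.7 |
| autumn | 1.25 | 41.0 | 8.8 | 49.0 |
| autumn | 2.50 | 41.6 | 8.9 | 50.2 |
| autumn | 5.00 | 41.4 | 8.6 | 49.1 |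
| autumn | 10.0 | 41.5 | 9.0 | 49.0 |

(standard deviation of a reading: 0.5 percentage points)

- free catalyst is single-handed; left-handed substrate and right-handed substrate are mirror images of each other, charged as a racemate, each of them at the stated concentration
- steps under discussion: coupling partner + catalyst intermediate B -> free catalyst + right-handed product; coupling partner + catalyst intermediate A -> free catalyst + left-handed product; free catalyst + right-handed substrate <-> catalyst intermediate B; free catalyst -> spent catalyst; free catalyst + left-handed substrate <-> catalyst intermediate A

- conversion of left-handed substrate and right-handed substrate together at 15 d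
- amount of left-handed product at 15 d, in percent of the left-handed substrate and right-handed substrate together charged
- amount of right-handed substrate at 15 d, in percent of the left-handed substrate and right-handed substrate together charged

**Small charge.** Take a free-catalyst charge of 0.1 mol%. In the dawn run the left-handed product reads 23.5% at 1.25 d and 23.4% at 10.0 d, so you needn't know the time well. You need to know what the charge buys before it is lost.

**What matters.** Let f be the fraction of left-handed substrate left and d = 0.200 the partner's excess over that substrate, in the same fraction. If turnover and loss both pass through free catalyst, product per catalyst lost goes as f(f+d). Integrating gives the budget W = ln[(f+d)/(f(1+d))]/d, which, with the equivalents of coupling partner held, grows with the loading and with the square of concentration. These settings are given, so the dawn plateau must be known well. Its mean product 23.8% gives f = 0.524 and W = 0.706. Scaled to midnight, W gives 35.7% of product, within that run's readings.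

**My reckoning.** This flask has W = 0.360, so f = 0.691 and left-handed product is 15.5%. The right-handed side is a small correction: the dawn readings put its loss at 0.0438 of right-handed substrate per left-handed product. That gives conversion 16.2% and right-handed substrate 49.3%.

**The forecast.** It says “the catalyst dies early” and gives 15.7%, 15.1% and 49.4%.

**The flask.** It gives 16.1%, 15.4% and 49.3%.

    coupling partner + catalyst intermediate B → free catalyst + right-handed product (k = 0.0660 /M/s)
    coupling partner + catalyst intermediate A → free catalyst + left-handed product (k = 4.50 /M/s)
    free catalyst + right-handed substrate ⇌ catalyst intermediate B (K = 21.0 /M, k = 1700 /M/s)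
    free catalyst → spent catalyst (k = 2.50 × 10⁻⁴ /s)
    free catalyst + left-handed substrate ⇌ catalyst intermediate A (K = 8.10 /M, k = 160 /M/s)

**Budget reused.** The flask keeps 69% of its left-handed substrate, against the budget's 69.1%. Two things acting together hold this flask's conversion at 16.1%: without the passing of free catalyst into spent catalyst it reaches 59.3%, and without the backward run from catalyst intermediate B to free catalyst and right-handed substrate it reaches 53.0%. A neighbour flask with 0.17 mol% of free catalyst has W = 0.612, which predicts 56.1% of its left-handed substrate left, and that flask stands at 56%.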